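**Retrosynthetic overview**
1. Last operation: acidolysis of a C15 tert-butyl ester.
2. Key disconnection C6–C7: intramolecular addition of a 2-(methoxycarbonyl)allylsilane to a C6 aldehyde. The silane is a β-acrylate-anion (homoenolate-type) donor, so C7, normally the electrophilic β-carbon of an enoate, attacks the electrophilic aldehyde carbon. This closes the cyclohexane, sets C6 and C7, and after lactonisation gives the α-methylene lactone.
3. C5–C10: enantioselective boron-enolate Ireland–Claisen rearrangement of an (E)-allyl itaconate sets C5 and the quaternary C10.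
4. Acyclic precursor: geraniol + itaconic anhydride. The prenyl end is cut by ozonolysis and rebuilt by D-proline α-aminoxylation (C8–O) and Wittig olefination with a silylmethyl ylide (C11–C13), then angeloylation.
5. Ring order: no ring until the key step; cyclohexane first (C6–C7), γ-lactone second, in the same step.

Assumption: atom labels follow elemane numbering (ring C5–C10, vinyl C1=C2, acrylic acid C3=C4–C15, lactone C11(=C13)–C12, methyl C14); the target is (5R,6R,7R,8S,10S) with a (Z)-2-methylbut-2-enoate (angelate) on O8; the facial sense of the (R,R) boron controller in step 8 is assigned by analogy with (E)-allyl esters, and its antipode is used if the sense is reversed.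

**Step 1**
Reactants: 1 geraniol [(2E)-3,7-dimethylocta-2,6-dien-1-ol]; 2 itaconic anhydride (3-methylideneoxolane-2,5-dione)
Product: 3 4-geranyl hydrogen itaconate (4-{[(2E)-3,7-dimethylocta-2,6-dien-1-yl]oxy}-2-methylidene-4-oxobutanoic acid)
Conditions: toluene, 70 °C, 12 h, no base
Reagents that add atoms: none
Why: Regioselective anhydride alcoholysis at the non-conjugated carbonyl gives the 4-ester with the acrylic acid (C15) free; no amine is used, so the anhydride does not isomerise to citraconic anhydride.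

**Step 2**
Reactants: 3 4-geranyl hydrogen itaconate
Product: 4 1-tert-butyl 4-[(2E)-3,7-dimethylocta-2,6-dien-1-yl] 2-methylidenebutanedioate
Conditions: Cl3CC(=NH)OtBu (2 equiv), CH2Cl2/cyclohexane, rt, 16 h
Reagents that add atoms: tert-butyl 2,2,2-trichloroacetimidate, CC(C)(C)OC(=N)C(Cl)(Cl)Cl
Why: Imidate tert-butylation of the carboxylic acid (self-catalysed by the acid, base-free) masks C15, so that the only free acid later in the route is C6.

**Step 3**
Reactants: 4 1-tert-butyl 4-geranyl itaconate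
Product: 5 1-tert-butyl 4-[(2E)-3-methyl-6-oxohex-2-en-1-yl] 2-methylidenebutanedioate
Conditions: O3 (1.0 equiv), CH2Cl2/MeOH, −78 °C; then Me2S, −78 °C → rt
Reagents that add atoms: ozone, [O-][O+]=O
Why: Chemoselective ozonolysis with reductive work-up: the remote trisubstituted alkene is far more electron-rich than the allylic-ester alkene and the acrylate, so one equivalent of ozone cleaves only it.

**Step 4**
Reactants: 6 methyl 2-(triphenyl-λ5-phosphanylidene)acetate (2.0 equiv); 7 (iodomethyl)trimethylsilane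
Product: 9 methyl 2-(triphenyl-λ5-phosphanylidene)-3-(trimethylsilyl)propanoate, via phosphonium iodide 8 (not isolated)
Conditions: EtOAc, reflux, 24 h; filter off the phosphonium salt
Reagents that add atoms: none
Why: C-alkylation of a stabilised phosphorus ylide followed by transylidation (salt method); the second equivalent of 6 deprotonates the new phosphonium salt.

**Step 5**
Reactants: 5 aldehyde; 9 silylmethyl ylide
Product: 11 1-tert-butyl 4-[(2E,5S,6Z)-5-(anilinooxy)-8-methoxy-3-methyl-8-oxo-7-[(trimethylsilyl)methyl]octa-2,6-dien-1-yl] 2-methylidenebutanedioate, via α-anilinooxy aldehyde 10 (not isolated)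
Conditions: PhNO (1.0 equiv, slow addition), D-proline (20 mol%), DMSO, rt, 30 min; then 9 (1.5 equiv), CH2Cl2, 0 °C → rt
Reagents that add atoms: nitrosobenzene, O=Nc1ccccc1
Why: Proline enamine catalysis (O-selective nitroso aldol, α-aminoxylation) sets C8: D-proline gives the (S)-aminoxy aldehyde, which is trapped at once by Wittig olefination with the stabilised ylide, placing the ester trans to C8 (6Z by priority rules).

**Step 6**
Reactants: 11 γ-anilinooxy enoate
Product: 12 1-tert-butyl 4-[(2E,5S,6Z)-5-hydroxy-8-methoxy-3-methyl-8-oxo-7-[(trimethylsilyl)methyl]octa-2,6-dien-1-yl] 2-methylidenebutanedioate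
Conditions: Zn dust, AcOH/THF/H2O (3:1:1), rt
Reagents that add atoms: none
Why: Reductive N–O bond cleavage by zinc in acetic acid leaves C8, the enoates and the ester-deactivated allylsilane untouched; the C8–OH is trans to the ester, so no butenolide forms.

**Step 7**
Reactants: 12 γ-hydroxy enoate; 13 angelic acid [(2Z)-2-methylbut-2-enoic acid]
Product: 15 1-tert-butyl 4-[(2E,5S,6Z)-8-methoxy-3-methyl-5-{[(2Z)-2-methylbut-2-enoyl]oxy}-8-oxo-7-[(trimethylsilyl)methyl]octa-2,6-dien-1-yl] 2-methylidenebutanedioate, via mixed anhydride 14 (not isolated)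
Conditions: 13, 2,4,6-Cl3C6H2COCl, Et3N, toluene, rt, 1 h; then 12, DMAP, rt
Reagents that add atoms: none
Why: Yamaguchi esterification (mixed anhydride, DMAP acyl transfer) is the standard way to make angelates without Z→E isomerisation to the tiglate; C8 is retained.

**Step 8**
Reactants: 15 (E)-allyl itaconate
Product: 18 (2R,3S,5S,6Z)-2-(3-tert-butoxy-3-oxoprop-1-en-2-yl)-3-ethenyl-8-methoxy-3-methyl-5-{[(2Z)-2-methylbut-2-enoyl]oxy}-8-oxo-7-[(trimethylsilyl)methyl]oct-6-enoic acid, via boron ketene acetal 16 (not isolated), via O-boryl carboxylate 17 (not isolated)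
Conditions: (4R,5R)-2-bromo-1,3-bis[(3,5-bis(trifluoromethyl)phenyl)sulfonyl]-4,5-diphenyl-1,3,2-diazaborolidine (1.3 equiv), Et3N, toluene/hexane, −78 °C then −20 → 4 °C, 72 h; H2O work-up
Reagents that add atoms: none
Why: Enantioselective Ireland–Claisen rearrangement through a chiral boron ketene acetal: soft enolisation of the doubly activated itaconate CH2 gives the E(O) enolate, and a chair transition state with the (E)-allyl unit (C14 methyl axial, C9 equatorial) forms C5–C10 with the 5R,10S relationship, the controller choosing the enolate face.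

**Step 9**
Reactants: 18 acid
Product: 20 methyl (2Z,4S,6S,7R)-7-(3-tert-butoxy-3-oxoprop-1-en-2-yl)-6-ethenyl-6-methyl-4-{[(2Z)-2-methylbut-2-enoyl]oxy}-8-oxo-2-[(trimethylsilyl)methyl]oct-2-enoate, via acid chloride 19 (not isolated)
Conditions: Me2C=C(Cl)NMe2, CH2Cl2, 0 °C; then LiAlH(OtBu)3, THF, −78 °C; use crude at once
Reagents that add atoms: none
Why: Neutral acid chloride formation and partial reduction with LiAlH(OtBu)3 (acid chloride → aldehyde) avoids base and leaves the other esters alone, so the epimerisable C5 centre next to the new aldehyde is kept.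

**Step 10**
Reactants: 20 aldehyde
Product: 22 tert-butyl 2-[(3aR,4S,6S,7R,7aR)-6-ethenyl-6-methyl-4-{[(2Z)-2-methylbut-2-enoyl]oxy}-3-methylidene-2-oxooctahydro-1-benzofuran-7-yl]prop-2-enoate, via hydroxy ester 21 (not isolated)
Conditions: TiCl4 (2.0 equiv), CH2Cl2, −78 °C, 1 h; aq. NaHCO3; then CSA (10 mol%), CH2Cl2, rt
Reagents that add atoms: none
Why: Intramolecular Hosomi–Sakurai allylation by the 2-(methoxycarbonyl)allylsilane through a chair-like synclinal transition state with the C5 acrylate, C8 angelate, C6=O and C7=C11 all equatorial and only the C10 methyl axial (an axial C6–O would be 1,3-diaxial to that methyl) sets C6 and C7 trans to each other and to C5 and C8, the minor silane geometric isomer converges, and the trans γ-hydroxy methyl ester then lactonises under acid while the tert-butyl ester does not.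

**Step 11**
Reactants: 22 lactone tert-butyl ester
Product: 23 2-[(3aR,4S,6S,7R,7aR)-6-ethenyl-6-methyl-4-{[(2Z)-2-methylbut-2-enoyl]oxy}-3-methylidene-2-oxooctahydro-1-benzofuran-7-yl]prop-2-enoic acid (CNP0256928.3)
Conditions: TFA/CH2Cl2 (1:4), 0 °C → rt
Reagents that add atoms: none
Why: Acidolysis of the tert-butyl ester (loss of isobutene); the lactone, the angelate and the alkenes are stable to brief TFA, and no stereocentre is touched.

**Compound list**
1 | geraniol | CC(C)=CCC/C(C)=C/CO | starting material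
2 | itaconic anhydride | C=C1CC(=O)OC1=O | starting material
3 | 4-geranyl hydrogen itaconate | OC(=O)C(=C)CC(=O)OC/C=C(\C)CCC=C(C)C | intermediate
4 | 1-tert-butyl 4-geranyl itaconate | C=C(CC(=O)OC/C=C(\C)CCC=C(C)C)C(=O)OC(C)(C)C | intermediate
5 | 1-tert-butyl 4-[(2E)-3-methyl-6-oxohex-2-en-1-yl] 2-methylidenebutanedioate | C=C(CC(=O)OC/C=C(\C)CCC=O)C(=O)OC(C)(C)C | intermediate
6 | methyl 2-(triphenyl-λ5-phosphanylidene)acetate | COC(=O)C=P(c1ccccc1)(c1ccccc1)c1ccccc1 | starting material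
7 | (iodomethyl)trimethylsilane | C[Si](C)(C)CI | starting material
8 | [1-methoxy-1-oxo-3-(trimethylsilyl)propan-2-yl]triphenylphosphonium iodide | COC(=O)C(C[Si](C)(C)C)[P+](c1ccccc1)(c1ccccc1)c1ccccc1.[I-] | intermediate (not isolated)
9 | methyl 2-(triphenyl-λ5-phosphanylidene)-3-(trimethylsilyl)propanoate | COC(=O)C(C[Si](C)(C)C)=P(c1ccccc1)(c1ccccc1)c1ccccc1 | intermediate
10 | 1-tert-butyl 4-[(2E,5S)-5-(anilinooxy)-3-methyl-6-oxohex-2-en-1-yl] 2-methylidenebutanedioate | C=C(CC(=O)OC/C=C(\C)C[C@H](ONc1ccccc1)C=O)C(=O)OC(C)(C)C | intermediate (not isolated)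
11 | γ-anilinooxy enoate (2E,5S,6Z), name as in step 5 | C=C(CC(=O)OC/C=C(\C)C[C@H](ONc1ccccc1)/C=C(\C[Si](C)(C)C)C(=O)OC)C(=O)OC(C)(C)C | intermediate
12 | γ-hydroxy enoate (2E,5S,6Z), name as in step 6 | C=C(CC(=O)OC/C=C(\C)C[C@H](O)/C=C(\C[Si](C)(C)C)C(=O)OC)C(=O)OC(C)(C)C | intermediate
13 | angelic acid | C/C=C(/C)C(=O)O | starting material
14 | (2Z)-2-methylbut-2-enoic 2,4,6-trichlorobenzoic anhydride | C/C=C(/C)C(=O)OC(=O)c1c(Cl)cc(Cl)cc1Cl | intermediate (not isolated)
15 | C8 angelate (2E,5S,6Z), name as in step 7 | C=C(CC(=O)OC/C=C(\C)C[C@H](OC(=O)/C(C)=C\C)/C=C(\C[Si](C)(C)C)C(=O)OC)C(=O)OC(C)(C)C | intermediate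
16 | boron ketene acetal of 15: C6(=C5)–O–B[(4R,5R)-diazaborolidinyl], C4 cis to the allyloxy oxygen, C8 S | C=C(/C=C(/OB1N(S(=O)(=O)c2cc(cc(c2)C(F)(F)F)C(F)(F)F)[C@H](c2ccccc2)[C@@H](c2ccccc2)N1S(=O)(=O)c1cc(cc(c1)C(F)(F)F)C(F)(F)F)OC/C=C(\C)C[C@H](OC(=O)/C(C)=C\C)/C=C(\C[Si](C)(C)C)C(=O)OC)C(=O)OC(C)(C)C | intermediate (not isolated)
17 | O-[(4R,5R)-diazaborolidinyl] ester of acid 18 | O=C(OB1N(S(=O)(=O)c2cc(cc(c2)C(F)(F)F)C(F)(F)F)[C@H](c2ccccc2)[C@@H](c2ccccc2)N1S(=O)(=O)c1cc(cc(c1)C(F)(F)F)C(F)(F)F)[C@@H](C(=C)C(=O)OC(C)(C)C)[C@](C)(C=C)C[C@H](OC(=O)/C(C)=C\C)/C=C(\C[Si](C)(C)C)C(=O)OC | intermediate (not isolated)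
18 | (2R,3S,5S,6Z) acid, name as in step 8 (elemane 5R,8S,10S) | OC(=O)[C@@H](C(=C)C(=O)OC(C)(C)C)[C@](C)(C=C)C[C@H](OC(=O)/C(C)=C\C)/C=C(\C[Si](C)(C)C)C(=O)OC | intermediate
19 | acyl chloride of 18 | ClC(=O)[C@@H](C(=C)C(=O)OC(C)(C)C)[C@](C)(C=C)C[C@H](OC(=O)/C(C)=C\C)/C=C(\C[Si](C)(C)C)C(=O)OC | intermediate (not isolated)
20 | (2Z,4S,6S,7R) aldehyde, name as in step 9 | O=C[C@@H](C(=C)C(=O)OC(C)(C)C)[C@](C)(C=C)C[C@H](OC(=O)/C(C)=C\C)/C=C(\C[Si](C)(C)C)C(=O)OC | intermediate
21 | tert-butyl 2-[(1R,2S,4S,5S,6R)-2-ethenyl-6-hydroxy-5-(3-methoxy-3-oxoprop-1-en-2-yl)-2-methyl-4-{[(2Z)-2-methylbut-2-enoyl]oxy}cyclohexyl]prop-2-enoate (all ring substituents equatorial except the methyl) | C=C[C@]1(C)C[C@H](OC(=O)/C(C)=C\C)[C@@H](C(=C)C(=O)OC)[C@H](O)[C@H]1C(=C)C(=O)OC(C)(C)C | intermediate (not isolated)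
22 | lactone tert-butyl ester (3aR,4S,6S,7R,7aR), name as in step 10 | C=C[C@]1(C)C[C@H](OC(=O)/C(C)=C\C)[C@H]2C(=C)C(=O)O[C@@H]2[C@H]1C(=C)C(=O)OC(C)(C)C | intermediate
23 | CNP0256928.3, name as in step 11 | C=C[C@]1(C)C[C@H](OC(=O)/C(C)=C\C)[C@H]2C(=C)C(=O)O[C@@H]2[C@H]1C(=C)C(=O)O | target

**Count and risks**
Total steps: 11. Longest linear sequence: 10 (steps 1–3 and 5–11 from geraniol; step 4 is a side branch).

The three steps most likely to fail are 5, 8 and 10; step 10 is the riskiest.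

Step 5. The α-aminoxy aldehyde is labile and the α-branched ylide is slow, so racemisation or a low yield is possible. The fallback sets out from 5 and returns at 12. It uses an α-oxyamination that gives an isolable adduct: a chiral imidazolidinone (the enantiomer that gives S), TEMPO, FeCl3 (10 mol%), NaNO2 and O2 in DMF convert 5 into the configurationally stable (S)-α-(2,2,6,6-tetramethylpiperidin-1-yloxy) aldehyde F1. This is purified and olefinated with ylide 9 at 40 °C to the TEMPO ether F2, and Zn/AcOH cleaves the N–O bond to give alcohol 12.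

Step 8. The enolate geometry and the facial sense of the boron controller are not proven on an itaconate carrying three other esters. The fallback sets out from 15 and returns at 18. It gives up external reagent control and uses the resident C8 centre as a resolving handle. LiHMDS with TMSCl/Et3N in THF (−78 °C → rt) turns 15 into the trimethylsilyl ketene acetal F3, which rearranges through the same chair on both enolate faces to the trimethylsilyl ester of 18 F4 and the trimethylsilyl ester of the (5S,10R) diastereomer F5. Aqueous work-up gives acid 18 and the diastereomeric acid F6, which are separated by chromatography, at best half of the material.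

Step 10. The ester-deactivated silane may not react, or the ring fusion may come out cis. The fallback sets out from 5 and returns at 21. It replaces silicon by an allylmetal made by palladium/indium chemistry that reacts through a closed transition state.
- The aminoxy aldehyde 10 made from 5 is olefinated with methyl 2-(dimethoxyphosphoryl)-3-hydroxypropanoate (K2CO3, THF/H2O, Horner–Wadsworth–Emmons) to the 2-(hydroxymethyl) enoate F7.
- Zn/AcOH gives diol F8, and Yamaguchi esterification with two equivalents of 13 gives bis-angelate F9.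
- The step 8 rearrangement, through boron ketene acetal F10 and O-boryl carboxylate F11, gives acid F12.
- The step 9 protocol, through acid chloride F13, gives aldehyde F14.
- Pd(PPh3)4 (5 mol%) and InI (1.5 equiv) in THF ionise the primary allylic angelate. Monovalent indium reduces the allylpalladium intermediate to the allylindium species F15 (trivalent indium), whose geometric isomers interconvert.
- F15 adds to the aldehyde through a chair Zimmerman–Traxler transition state to give hydroxy ester 21, which is lactonised with CSA as in step 10.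

**Further compounds**
F1 | step 5 | 1-tert-butyl 4-[(2E,5S)-3-methyl-6-oxo-5-[(2,2,6,6-tetramethylpiperidin-1-yl)oxy]hex-2-en-1-yl] 2-methylidenebutanedioate | C=C(CC(=O)OC/C=C(\C)C[C@H](ON1C(C)(C)CCCC1(C)C)C=O)C(=O)OC(C)(C)C
F2 | step 5 | TEMPO ether of 12 (2E,5S,6Z) | C=C(CC(=O)OC/C=C(\C)C[C@H](ON1C(C)(C)CCCC1(C)C)/C=C(\C[Si](C)(C)C)C(=O)OC)C(=O)OC(C)(C)C
F3 | step 8 | trimethylsilyl ketene acetal of 15 (C4 cis to the allyloxy oxygen) | C=C(/C=C(/O[Si](C)(C)C)OC/C=C(\C)C[C@H](OC(=O)/C(C)=C\C)/C=C(\C[Si](C)(C)C)C(=O)OC)C(=O)OC(C)(C)C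
F4 | step 8 | trimethylsilyl ester of 18 | C[Si](C)(C)OC(=O)[C@@H](C(=C)C(=O)OC(C)(C)C)[C@](C)(C=C)C[C@H](OC(=O)/C(C)=C\C)/C=C(\C[Si](C)(C)C)C(=O)OC
F5 | step 8 | trimethylsilyl ester of the (2S,3R,5S) diastereomer of 18 | C[Si](C)(C)OC(=O)[C@H](C(=C)C(=O)OC(C)(C)C)[C@@](C)(C=C)C[C@H](OC(=O)/C(C)=C\C)/C=C(\C[Si](C)(C)C)C(=O)OC
F6 | step 8 | (2S,3R,5S,6Z) diastereomer of acid 18 | OC(=O)[C@H](C(=C)C(=O)OC(C)(C)C)[C@@](C)(C=C)C[C@H](OC(=O)/C(C)=C\C)/C=C(\C[Si](C)(C)C)C(=O)OC
F7 | step 10 | 1-tert-butyl 4-[(2E,5S,6E)-5-(anilinooxy)-7-(hydroxymethyl)-8-methoxy-3-methyl-8-oxoocta-2,6-dien-1-yl] 2-methylidenebutanedioate | C=C(CC(=O)OC/C=C(\C)C[C@H](ONc1ccccc1)/C=C(\CO)C(=O)OC)C(=O)OC(C)(C)C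
F8 | step 10 | 5-hydroxy-7-(hydroxymethyl) diol from F7 | C=C(CC(=O)OC/C=C(\C)C[C@H](O)/C=C(\CO)C(=O)OC)C(=O)OC(C)(C)C
F9 | step 10 | bis-angelate of F8 | C=C(CC(=O)OC/C=C(\C)C[C@H](OC(=O)/C(C)=C\C)/C=C(\COC(=O)/C(C)=C\C)C(=O)OC)C(=O)OC(C)(C)C
F10 | step 10 | boron ketene acetal of F9 (boron group as in 16) | C=C(/C=C(/OB1N(S(=O)(=O)c2cc(cc(c2)C(F)(F)F)C(F)(F)F)[C@H](c2ccccc2)[C@@H](c2ccccc2)N1S(=O)(=O)c1cc(cc(c1)C(F)(F)F)C(F)(F)F)OC/C=C(\C)C[C@H](OC(=O)/C(C)=C\C)/C=C(\COC(=O)/C(C)=C\C)C(=O)OC)C(=O)OC(C)(C)C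
F11 | step 10 | O-boryl ester of F12 (boron group as in 17) | O=C(OB1N(S(=O)(=O)c2cc(cc(c2)C(F)(F)F)C(F)(F)F)[C@H](c2ccccc2)[C@@H](c2ccccc2)N1S(=O)(=O)c1cc(cc(c1)C(F)(F)F)C(F)(F)F)[C@@H](C(=C)C(=O)OC(C)(C)C)[C@](C)(C=C)C[C@H](OC(=O)/C(C)=C\C)/C=C(\COC(=O)/C(C)=C\C)C(=O)OC
F12 | step 10 | (2R,3S,5S,6E)-2-(3-tert-butoxy-3-oxoprop-1-en-2-yl)-3-ethenyl-8-methoxy-3-methyl-5-{[(2Z)-2-methylbut-2-enoyl]oxy}-7-({[(2Z)-2-methylbut-2-enoyl]oxy}methyl)-8-oxooct-6-enoic acid | OC(=O)[C@@H](C(=C)C(=O)OC(C)(C)C)[C@](C)(C=C)C[C@H](OC(=O)/C(C)=C\C)/C=C(\COC(=O)/C(C)=C\C)C(=O)OC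
F13 | step 10 | acyl chloride of F12 | ClC(=O)[C@@H](C(=C)C(=O)OC(C)(C)C)[C@](C)(C=C)C[C@H](OC(=O)/C(C)=C\C)/C=C(\COC(=O)/C(C)=C\C)C(=O)OC
F14 | step 10 | aldehyde from F12 (C6 CHO) | O=C[C@@H](C(=C)C(=O)OC(C)(C)C)[C@](C)(C=C)C[C@H](OC(=O)/C(C)=C\C)/C=C(\COC(=O)/C(C)=C\C)C(=O)OC
F15 | step 10 | allylindium iodide angelate from F14 (indium on C13) | O=C[C@@H](C(=C)C(=O)OC(C)(C)C)[C@](C)(C=C)C[C@H](OC(=O)/C(C)=C\C)/C=C(\C[In](I)OC(=O)/C(C)=C\C)C(=O)OC
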